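## Retrosynthetic overview
1. The target (R) is disconnected at the last aromatic C–H of ring A, which is the only free ring position in the des‑prenyl dimer **13**. The last step is therefore a C‑prenylation, which avoids prenylating the ring A monomer with ambiguous regiochemistry.
2. The diarylmethine stereocentre is set by a catalytic enantioselective 1,4‑addition of 2,4‑dihydroxy‑6‑methoxyacetophenone (**8**) to an alkyl ortho‑quinone methide (o‑QM). The o‑QM is generated from the benzylic sulfone **11**, made from 3‑prenylphloroacetophenone (**3**), isovaleraldehyde and sulfinate. This replaces the usual racemic aldehyde double Friedel–Crafts condensation followed by resolution.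
3. No ring is built. Both arenes come from commercial phloroacetophenone (**1**). Ring B is made by mono‑C‑prenylation. Ring A is made by dibenzylation, methylation and hydrogenolysis.

**Assumptions**
- The nucleophilic carbon of **8** is the one between the two OH groups (C3 of the acetophenone). This is the usual site for resacetophenones, and it is the position that carries the methine bridge in the target.
- The sense of asymmetric induction cannot be predicted from first principles. The (R,R)‑catalyst is assumed to give the (R)‑target; if the (S)‑target forms, use the (S,S)‑catalyst.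
- CIP note: in the target, ring A (OMe) outranks ring B. In **13**, ring A has no prenyl group and the order reverses, so the same spatial arrangement is labelled (S).

## Route

**Step 1**
Reactants: 1 (2',4',6'‑trihydroxyacetophenone); 2 (prenyl bromide)
Product: 3 (1‑(2,4,6‑trihydroxy‑3‑(3‑methylbut‑2‑en‑1‑yl)phenyl)ethanone)
Conditions: 2 (1.0 equiv), KOH (2.2 equiv), H2O, 0 °C to rt, 2 h; chromatograph away the diprenyl product
Reagents that add atoms: prenyl bromide, CC(C)=CCBr
Why: The acylphloroglucinolate is a C‑nucleophile, so this is a C‑alkylation (SN2) at a free ring carbon between two OH groups; 1 equiv of bromide limits diprenylation.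

**Step 2**
Reactants: 1; 4 (benzyl bromide)
Product: 5 (1‑(4,6‑bis(benzyloxy)‑2‑hydroxyphenyl)ethanone)
Conditions: 4 (2.2 equiv), K2CO3, acetone, reflux
Reagents that add atoms: benzyl bromide, BrCc1ccccc1
Why: Williamson O‑benzylation occurs at the two non‑chelated OH groups; the OH chelated to the C=O is left free.

**Step 3**
Reactants: 5; 6 (methyl iodide)
Product: 7 (1‑(4,6‑bis(benzyloxy)‑2‑methoxyphenyl)ethanone)
Conditions: 6 (3 equiv), K2CO3, DMF, 60 °C
Reagents that add atoms: methyl iodide, CI
Why: O‑methylation of the chelated phenol is driven by the polar solvent and excess MeI, and it places OMe ortho to the acetyl group as required for ring A.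

**Step 4**
Reactants: 7
Product: 8 (1‑(2,4‑dihydroxy‑6‑methoxyphenyl)ethanone)
Conditions: H2 (1 atm), 10% Pd/C, EtOAc/MeOH, rt, 2 h
Reagents that add atoms: none
Why: Hydrogenolysis of both benzyl ethers; the aryl methyl ether and the aryl ketone survive at 1 atm and rt, and no prenyl group is yet present to be reduced.

**Step 5**
Reactants: 3; 9 (isovaleraldehyde); 10 (sodium p‑toluenesulfinate)
Product: 11 (rac‑1‑[2,4,6‑trihydroxy‑3‑(3‑methylbut‑2‑en‑1‑yl)‑5‑(3‑methyl‑1‑tosylbutyl)phenyl]ethanone)
Conditions: 9 (1.5 equiv), 10 (2 equiv), HCO2H/H2O, 35 °C, 24 h
Reagents that add atoms: isovaleraldehyde, CC(C)CC=O; sodium p‑toluenesulfinate, Cc1ccc(cc1)S(=O)[O-].[Na+]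
Why: Aldehyde hydroxyalkylation at the single free ring position gives an o‑QM precursor that sulfinate traps as a benzylic sulfone (three‑component sulfinic acid–aldehyde–phenol condensation); the stereocentre of **11** is racemic and is destroyed in step 6.

**Step 6**
Reactants: 11 (sulfone); 8 (2',4'‑dihydroxy‑6'‑methoxyacetophenone)
Product: 13 ((S)‑1‑[3‑[1‑(5‑acetyl‑2,4,6‑trihydroxy‑3‑(3‑methylbut‑2‑en‑1‑yl)phenyl)‑3‑methylbutyl]‑2,4‑dihydroxy‑6‑methoxyphenyl]ethanone; same spatial arrangement as the (R)‑target)
Conditions: 12 (10 mol %), NaHCO3 (1.5 equiv), 8 (1.5 equiv), toluene/CH2Cl2 (4:1), 0 °C to rt, 48 h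
Reagents that add atoms: none (the catalyst and base are not incorporated; sulfinate is lost)
Why: Proposed new method: the mild base deprotonates the ring B phenol of **11** and expels sulfinate (E1cB) to give the achiral alkyl o‑QM, whose carbonyl oxygen is H‑bonded by the thiourea of **12**, while the tertiary amine deprotonates the 4‑OH of **8**. The resulting phenolate carbon between the two OH groups adds to one face of the o‑QM (the two faces differ by H versus isobutyl), which sets the stereocentre; the closest known reaction is the bifunctional‑organocatalytic 1,4‑addition of 1,3‑dicarbonyls or naphthols to o‑QMs generated from 2‑(1‑tosylalkyl)phenols.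

**Step 7**
Reactants: 13; 2 (prenyl bromide)
Product: 14 (target, (R))
Conditions: 2 (1.05 equiv), KOH (3 equiv), MeOH/H2O 1:1, 0 °C, 1 h
Reagents that add atoms: prenyl bromide, CC(C)=CCBr
Why: C‑Prenylation of the ring A phenolate (4‑O⁻, para to acetyl) occurs ortho at the only remaining aromatic C–H, as in step 1; the stereocentre is untouched because racemization would need retro‑Friedel–Crafts to the o‑QM, which is slow at 0 °C for this short reaction time.

## Compound list
1 | 2',4',6'‑trihydroxyacetophenone | CC(=O)c1c(O)cc(O)cc1O | starting material
2 | prenyl bromide | CC(C)=CCBr | starting material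
3 | 3‑prenyl‑2',4',6'‑trihydroxyacetophenone | CC(=O)c1c(O)cc(O)c(CC=C(C)C)c1O | intermediate
4 | benzyl bromide | BrCc1ccccc1 | starting material
5 | 4',6'‑bis(benzyloxy)‑2'‑hydroxyacetophenone | CC(=O)c1c(O)cc(OCc2ccccc2)cc1OCc1ccccc1 | intermediate
6 | methyl iodide | CI | starting material
7 | 4',6'‑bis(benzyloxy)‑2'‑methoxyacetophenone | CC(=O)c1c(OC)cc(OCc2ccccc2)cc1OCc1ccccc1 | intermediate
8 | 2',4'‑dihydroxy‑6'‑methoxyacetophenone | CC(=O)c1c(OC)cc(O)cc1O | intermediate
9 | isovaleraldehyde | CC(C)CC=O | starting material
10 | sodium p‑toluenesulfinate | Cc1ccc(cc1)S(=O)[O-].[Na+] | starting material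
11 | rac‑tosyl o‑QM precursor from 3 and 9 | CC(=O)c1c(O)c(C(CC(C)C)S(=O)(=O)c2ccc(C)cc2)c(O)c(CC=C(C)C)c1O | intermediate
12 | (R,R)‑Takemoto bifunctional thiourea organocatalyst (commercial) | CN(C)[C@@H]1CCCC[C@H]1NC(=S)Nc1cc(C(F)(F)F)cc(C(F)(F)F)c1 | starting material
13 | des‑prenyl dimer (same spatial arrangement as target; (S) by CIP) | COc1cc(O)c([C@H](CC(C)C)c2c(O)c(CC=C(C)C)c(O)c(C(C)=O)c2O)c(O)c1C(C)=O | intermediate
14 | CID44559660 ((R)) | COc1c(CC=C(C)C)c(O)c([C@H](CC(C)C)c2c(O)c(CC=C(C)C)c(O)c(C(C)=O)c2O)c(O)c1C(C)=O | target

**Total steps:** 7
**Longest linear sequence:** 5 steps (1 → 5 → 7 → 8 → 13 → 14, i.e. steps 2, 3, 4, 6, 7)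

## Three steps most likely to fail
1. **Step 6 (enantioselective o‑QM addition).** Alkyl o‑QMs can tautomerize to the 2‑alkenylphenol. Attack at the other ring‑A carbon (between OH and OMe) or O‑attack can compete. The highly acidic polyphenolic substrates may also override the catalyst's H‑bonding, and the product can racemize by retro‑Friedel–Crafts.
   Fallback: make racemic **13** (or **14**) with an achiral base, then resolve by preparative chiral SFC/HPLC, or by crystallization‑induced dynamic resolution as a cinchonine or cinchonidine salt (alkaloid chosen for the target's configuration), exploiting the labile stereocentre.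
2. **Step 7 (late‑stage prenylation).** Competing O‑prenylation, dearomative C‑prenylation, or base‑mediated racemization may occur.
   Fallback: prenylate **8** before coupling (separate the C5‑prenyl regioisomer) and run the asymmetric coupling with the prenylated ring A nucleophile, so the coupling becomes the last step.
3. **Step 5 (sulfone formation).** The sulfone of such an electron‑rich acylphloroglucinol may be unstable to isolation, bis(ring B)methane may form, and the prenyl phenol may cyclize to a chroman in formic acid.
   Fallback: skip the sulfone and generate the o‑QM in situ by a catalytic three‑component reaction of **3**, **9** and **8** under chiral Brønsted‑acid catalysis (e.g. a BINOL phosphoric acid).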